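Catalysis slow enough to share its starting material with a side reaction is what these runs suggest: Monday's flask read 14 % and then 14 %, so I took its starting material to have ended there, as target or quenched substrate.

| setting | Friday's | Tuesday's | Monday's | Thursday's | violet | red |
|---|---|---|---|---|---|---|
| starting material | 0.050 M | 0.050 M | 0.050 M | 0.050 M | 0.050 M | 0.050 M |
| second substrate | 0.050 M | 0.050 M | 0.050 M | 0.089 M | 0.0500 M | 0.150 M |
| protic impurity | 0.018 M | 0.032 M | 0.064 M | 0.015 M | 0.0150 M | 0.0600 M |
| free catalyst | 0.25 mM | 0.25 mM | 0.25 mM | 0.25 mM | 0.25 mM | 0.25 mM |
| remark | run made earlier | run made earlier | run made earlier | run made earlier |  |  |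
| time |  |  |  |  | 1.0 h | 3.0 h |

| run | time / min | target / % |
|---|---|---|
| Friday's | 2.50 | 6 |
| Friday's | 8.00 | 23 |
| Friday's | 15.0 | 31 |
| Friday's | 20.0 | 34 |
| Friday's | 30.0 | 44 |
| Tuesday's | 2.50 | 7 |
| Tuesday's | 5.00 | 14 |
| Tuesday's | 8.00 | 17 |
| Tuesday's | 15.0 | 23 |
| Tuesday's | 30.0 | 33 |
| Monday's | 2.50 | 5 |
| Monday's | 5.00 | 10 |
| Monday's | 8.00 | 12 |
| Monday's | 15.0 | 14 |
| Monday's | 30.0 | 14 |
| Thursday's | 2.50 | 7 |
| Thursday's | 8.00 | 18 |
| Thursday's | 15.0 | 28 |
| Thursday's | 20.0 | 34 |
| Thursday's | 30.0 | 43 |

(each reading ± 1.5 percentage points)

- the winner by amount of target, in percent of the starting material charged; "neither" if no more than 2 percentage points parts them (violet / red / neither)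
- how much target is there at the end, in percent of the starting material charged: violet
- how much target is there at the end, in percent of the starting material charged: red

I solved the two ends and joined them, leaving the homo dimer aside. Taking the catalyst's rate as proportional to the starting material, at each moment catalyst and impurity share the starting material as the even level stands to the impurity present. Summed while the impurity falls, this makes target equal to the even level times ln(impurity charged / impurity left).

Monday's readings put it at 6.28 mM: this is the even level, the impurity concentration at which, with Monday's charges of catalyst and second substrate, catalyst and impurity take starting material equally fast.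

Red's impurity charge exceeds its starting material, so, leaving its second substrate aside, I let it quench Monday's share, which gives 15.8 % target. In violet, the impurity, if spent whole, leaves 70.0 % for target and dimer together, and Friday's, with more impurity than violet, already read 44 % at 30.0 min, so I expected violet ahead.

The forecast said violet, with 62 % for violet and 12 % for red: “the impurity removes starting material stoichiometrically and quite fast”.

The simulation gave violet, with violet 56.9 % and red 10.9 %. The forecast's violet figure is what first-order growth to completion through Friday's last reading gives.

    starting material + free catalyst ⇌ catalyst intermediate A (K = 22.0 M⁻¹, k = 360 M⁻¹ min⁻¹)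
    catalyst intermediate A → free catalyst + target (k = 42.0 min⁻¹)
    second substrate + free catalyst ⇌ catalyst intermediate B (K = 12.0 M⁻¹, k = 240 M⁻¹ min⁻¹)
    catalyst intermediate B → free catalyst + second product (k = 6.50 min⁻¹)
    2 starting material → homo dimer (k = 0.190 M⁻¹ min⁻¹)
    starting material + protic impurity → quenched substrate (k = 6.20 M⁻¹ min⁻¹)

The gap is mainly the difference in protic impurity: with that difference taken away, red's impurity set at violet's amount, red gives 55.7 %. Red kept 28 % of its impurity, so red's own even level comes to 4.32 mM, lower than Monday's. The difference in second substrate is only a part of the gap: with that difference taken away, red's second substrate set at violet's amount, red gives 15.4 %.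

Violet read at 15 min has 8.2 % of its impurity left, so the even level gives 31.4 % target. The simulation gives 32.4 %.

The readings are calculated for an exercise; scatter was added.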